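The upper pyran ring (O1, C2, C3, C4, C4a, C8a) is cut at O1–C2 and C3–C4. This reveals an o-quinone methide on the upper A-ring, whose methide carbon (future C4) is already bonded to C8 of benzylated (+)-catechin, and 3,4-dibenzyloxystyrene as the C2–C3 unit. A chiral Brønsted-acid-catalysed [4+2] cycloaddition then closes that ring, forms both bonds and sets the 2,4-cis (2S,4S) pair in one operation. The precursor is a diaryl carbinol carrying a single free ortho-phenol, assembled from 8-lithio-penta-O-benzylcatechin and 4-benzyloxysalicylaldehyde. Global hydrogenolysis finishes the synthesis.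

Key step: step 6

Assumption: 3,4-dibenzyloxybenzaldehyde and 4-benzyloxy-2-hydroxybenzaldehyde are bought as such; each is otherwise one benzylation away from the parent dihydroxybenzaldehyde.
Assumption: the route is written for the catalyst antipode that favours the (2S,4S) series; the first run shows which one that is.
Remark: the target and the intermediate structures were checked atom by atom and needed no correction. The upper unit is (2S,4S), 2,4-cis; the lower unit is (2R,3S), as in (+)-catechin.

Step 1
Reactants: 1 (+)-catechin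
Product: 2 5,7,3',4'-tetra-O-benzylcatechin
Conditions: BnBr (4.4 equiv), K2CO3, DMF, 0 °C → rt
Reagents that add atoms: benzyl bromide, BrCc1ccccc1
Why: Williamson etherification in which carbonate deprotonates only the four phenols, so the secondary 3-OH should stay free and the two catechin stereocentres, which take no part, should be kept.

Step 2
Reactants: 2 5,7,3',4'-tetra-O-benzylcatechin
Product: 3 8-bromo-5,7,3',4'-tetra-O-benzylcatechin
Conditions: NBS (1.0 equiv), CH2Cl2, −78 °C → rt
Reagents that add atoms: N-bromosuccinimide, O=C1CCC(=O)N1Br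
Why: Electrophilic aromatic bromination of the phloroglucinol-type A-ring, where attack at C8 over C6 is the established preference for 5,7-di-O-benzylated flavan-3-ols, and one equivalent at low temperature should stop at the monobromide.

Step 3
Reactants: 3 8-bromo-5,7,3',4'-tetra-O-benzylcatechin
Product: 4 8-bromo-3,5,7,3',4'-penta-O-benzylcatechin
Conditions: NaH, BnBr, DMF, 0 °C → rt
Reagents that add atoms: benzyl bromide, BrCc1ccccc1
Why: Williamson etherification of the secondary alkoxide caps the last acidic proton so that no organolithium is wasted in step 5, and the benzyl group leaves with the others in step 7.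

Step 4
Reactants: 5 3,4-dibenzyloxybenzaldehyde
Product: 6 3,4-dibenzyloxystyrene
Conditions: Ph3PCH3Br, KOtBu, THF, 0 °C → rt
Reagents that add atoms: methyltriphenylphosphonium bromide, C[P+](c1ccccc1)(c1ccccc1)c1ccccc1.[Br-]
Why: Wittig methylenation of a non-enolisable aryl aldehyde with the unstabilised ylide should give the terminal styrene cleanly, and no stereocentre is involved.

Step 5
Reactants: 4 8-bromo-3,5,7,3',4'-penta-O-benzylcatechin; 7 4-benzyloxy-2-hydroxybenzaldehyde
Product: 10 (4-benzyloxy-2-hydroxyphenyl)(penta-O-benzylcatechin-8-yl)methanol as both carbinol epimers, via aryllithium 8 (not isolated), via sodium phenoxide 9 (not isolated)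
Conditions: 4, n-BuLi, THF, −78 °C; then 9 (from 7, NaH, THF, 0 °C; 1.3 equiv), −78 → 0 °C; sat. aq NH4Cl; Et3N-deactivated SiO2
Reagents that add atoms: none
Why: Bromine–lithium exchange followed by 1,2-addition of the aryllithium to the aldehyde, in which prior conversion of the cheap aldehyde into its sodium phenoxide removes the only acidic proton so the valuable aryllithium is spent on C–C bond formation alone; the new carbinol centre is formed without control because it becomes sp2 in step 6.

Step 6
Reactants: 10 (4-benzyloxy-2-hydroxyphenyl)(penta-O-benzylcatechin-8-yl)methanol; 6 3,4-dibenzyloxystyrene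
Product: 12 octa-O-benzyl target with the (2S,4S)-2,4-cis upper flavan on catechin C8, via o-quinone methide 11 (not isolated)
Conditions: 3,3'-bis(2,4,6-triisopropylphenyl)-BINOL N-triflylphosphoramide (10 mol%, the enantiomer that sets the 2S,4S pair), 6 (3 equiv), CH2Cl2, −40 → −10 °C, 10 added slowly
Reagents that add atoms: none
Why: The acid ionises the doubly benzylic carbinol of 10 (either epimer) to the E-configured o-quinone methide 11, which stays hydrogen-bonded or ion-paired to the chiral phosphoramide anion; the CH2 terminus of the alkoxystyrene then attacks the methide carbon (C3–C4) and the developing p-alkoxybenzyl cation is captured by the quinone oxygen (O1–C2) in a concerted, strongly asynchronous inverse-electron-demand hetero-Diels–Alder. The closest known reaction type is the Brønsted-acid-catalysed [4+2] cycloaddition of o-quinone methides generated from o-hydroxybenzhydrols with styrenes, which gives 2,4-cis-diarylchromans and has chiral phosphoric-acid-type variants. The pyran ring is closed by this intermolecular [4+2] mode (4π O=C8a–C4a=C4 with 2π C2=C3), both bonds forming suprafacially. C4 is set by which face of 11 the styrene reaches, and that face is chosen by the chiral counter-anion because the catechin centres are too far away to be relied on; C2 follows C4 through the endo arrangement of the styrene aryl, and 2,4-cis is also the more stable, diequatorial isomer. Regiochemistry comes from the polarisation of the styrene (nucleophilic CH2, cation-stabilising 4-alkoxyaryl), and only one quinone methide can form because 10 has a single free phenol. Competing Friedel–Crafts attack by C6 of a second catechin ring and styrene oligomerisation are held back by keeping 6 in excess and adding 10 slowly at low temperature.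

Step 7
Reactants: 12 octa-O-benzyl target
Product: 13 CNP0227165.3, (2R,3S)-2-(3,4-dihydroxyphenyl)-8-[(2S,4S)-2-(3,4-dihydroxyphenyl)-7-hydroxychroman-4-yl]chromane-3,5,7-triol
Conditions: H2 (1 atm), Pd(OH)2/C, THF/MeOH, rt; filtration under Ar
Reagents that add atoms: none
Why: Heterogeneous hydrogenolysis of all eight benzyl ethers under neutral conditions, which should leave the cyclic C2–O1 benzylic ethers and the four stereocentres untouched, as is usual for benzylated oligoflavans.

Compound list
1 | (+)-catechin, (2R,3S) | O[C@H]1Cc2c(O)cc(O)cc2O[C@@H]1c1ccc(O)c(O)c1 | starting material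
2 | 5,7,3',4'-tetra-O-benzylcatechin, (2R,3S), free 3-OH | O[C@H]1Cc2c(OCc3ccccc3)cc(OCc3ccccc3)cc2O[C@@H]1c1ccc(OCc2ccccc2)c(OCc2ccccc2)c1 | intermediate
3 | 8-bromo-5,7,3',4'-tetra-O-benzylcatechin, (2R,3S) | O[C@H]1Cc2c(OCc3ccccc3)cc(OCc3ccccc3)c(Br)c2O[C@@H]1c1ccc(OCc2ccccc2)c(OCc2ccccc2)c1 | intermediate
4 | 8-bromo-3,5,7,3',4'-penta-O-benzylcatechin, (2R,3S) | Brc1c(OCc3ccccc3)cc(OCc3ccccc3)c2c1O[C@H](c1ccc(OCc3ccccc3)c(OCc3ccccc3)c1)[C@@H](OCc1ccccc1)C2 | intermediate
5 | 3,4-dibenzyloxybenzaldehyde | O=Cc1ccc(OCc2ccccc2)c(OCc2ccccc2)c1 | starting material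
6 | 3,4-dibenzyloxystyrene | C=Cc1ccc(OCc2ccccc2)c(OCc2ccccc2)c1 | intermediate
7 | 4-benzyloxy-2-hydroxybenzaldehyde | O=Cc1ccc(OCc2ccccc2)cc1O | starting material
8 | 8-lithio-3,5,7,3',4'-penta-O-benzylcatechin, (2R,3S) | [Li]c1c(OCc3ccccc3)cc(OCc3ccccc3)c2c1O[C@H](c1ccc(OCc3ccccc3)c(OCc3ccccc3)c1)[C@@H](OCc1ccccc1)C2 | intermediate (not isolated)
9 | sodium 5-benzyloxy-2-formylphenoxide | [Na+].[O-]c1cc(OCc2ccccc2)ccc1C=O | intermediate (not isolated)
10 | (4-benzyloxy-2-hydroxyphenyl)[(2R,3S)-3,5,7-tris(benzyloxy)-2-(3,4-bis(benzyloxy)phenyl)chroman-8-yl]methanol, both carbinol epimers | OC(c1ccc(OCc3ccccc3)cc1O)c1c(OCc3ccccc3)cc(OCc3ccccc3)c2c1O[C@H](c1ccc(OCc3ccccc3)c(OCc3ccccc3)c1)[C@@H](OCc1ccccc1)C2 | intermediate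
11 | (E)-3-benzyloxy-6-{[(2R,3S)-3,5,7-tris(benzyloxy)-2-(3,4-bis(benzyloxy)phenyl)chroman-8-yl]methylidene}cyclohexa-2,4-dien-1-one (o-quinone methide) | O=C1C=C(OCc3ccccc3)C=C/C1=C\c1c(OCc3ccccc3)cc(OCc3ccccc3)c2c1O[C@H](c1ccc(OCc3ccccc3)c(OCc3ccccc3)c1)[C@@H](OCc1ccccc1)C2 | intermediate (not isolated)
12 | (2R,3S)-3,5,7-tris(benzyloxy)-2-[3,4-bis(benzyloxy)phenyl]-8-{(2S,4S)-7-benzyloxy-2-[3,4-bis(benzyloxy)phenyl]chroman-4-yl}chromane (octa-O-benzyl target, 2,4-cis upper unit) | c1ccccc1COc1ccc2c(c1)O[C@H](c1ccc(OCc3ccccc3)c(OCc3ccccc3)c1)C[C@@H]2c1c(OCc3ccccc3)cc(OCc3ccccc3)c2c1O[C@H](c1ccc(OCc3ccccc3)c(OCc3ccccc3)c1)[C@@H](OCc1ccccc1)C2 | intermediate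
13 | (2R,3S)-2-(3,4-dihydroxyphenyl)-8-[(2S,4S)-2-(3,4-dihydroxyphenyl)-7-hydroxychroman-4-yl]chromane-3,5,7-triol (CNP0227165.3) | Oc1ccc2c(c1)O[C@H](c1ccc(O)c(O)c1)C[C@@H]2c1c(O)cc(O)c2c1O[C@H](c1ccc(O)c(O)c1)[C@@H](O)C2 | target

Total step count: 7. Longest linear sequence: 6 steps (steps 1, 2, 3, 5, 6, 7).

Steps most likely to fail

Step 6. The chiral anion may discriminate poorly between the two faces of the hindered, twisted quinone methide, so that the (2R,4R)-cis series forms alongside the wanted one. The quinone methide may also be lost to Friedel–Crafts self-condensation, or the styrene to acid-induced oligomerisation. The fallback builds the C4–C8' bond by carbonyl addition and sets C4 by ionic reduction; it sets out from 4 and comes back at 12. 7-Hydroxychromone is benzylated (BnBr, K2CO3, DMF) to 7-benzyloxychromone F1. Asymmetric conjugate addition of 3,4-bis(benzyloxy)phenylboronic acid (Pd(II)/pyridine-oxazoline or Rh(I)/chiral diene, ligand antipode chosen for the 2S product) should give (S)-7-benzyloxy-2-[3,4-bis(benzyloxy)phenyl]chroman-4-one F2. Aryllithium 8, generated from 4 as in step 5 and transmetallated with CeCl3 to suppress enolisation and ring-opening of the flavanone, should add to the ketone to give the tertiary 4-aryl-flavan-4-ol F3. Ionic hydrogenation (Et3SiH, TFA, CH2Cl2, −78 °C) removes the tertiary benzylic hydroxyl through the C4 cation; axial hydride delivery on the face away from the C2 aryl should give the 2,4-cis compound 12.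

Step 5. The hindered aryllithium may add sluggishly to the electron-rich, poorly soluble phenoxide aldehyde and be protonated instead, which returns debrominated penta-O-benzylcatechin. The fallback masks the phenol instead of ionising it; it sets out from 7 and 4 and comes back at 10. Allylation of 7 (allyl bromide, K2CO3, DMF) gives 2-allyloxy-4-benzyloxybenzaldehyde F4, an ordinary electrophilic aldehyde. Addition of aryllithium 8 at −78 °C should give the O-allyl diaryl carbinol F5. Neutral Tsuji–Trost deallylation (cat. Pd(PPh3)4, morpholine, THF, rt) frees the phenol without ionising the carbinol and gives 10.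

Step 7. Removal of eight benzyl groups may stall at partly protected stages, or over-reduction may open the benzylic C2–O1 bonds of the pyran rings; the free polyphenol is also prone to air oxidation during isolation. The fallback replaces hydrogenolysis by Lewis-acid dealkylation; it sets out from 12 and comes back at 13. BCl3 with pentamethylbenzene as cation scavenger (CH2Cl2, −78 °C, methanol quench) should cleave the aryl and alkyl benzyl ethers without hydrogen; no new compound is made on this way (F0).

Further compounds
F1 | step 6 | 7-benzyloxy-4H-chromen-4-one | O=c1ccoc2cc(OCc3ccccc3)ccc12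
F2 | step 6 | (S)-7-benzyloxy-2-[3,4-bis(benzyloxy)phenyl]chroman-4-one | c1ccccc1COc1ccc2c(c1)O[C@H](c1ccc(OCc3ccccc3)c(OCc3ccccc3)c1)CC2=O
F3 | step 6 | (2S)-7-benzyloxy-2-[3,4-bis(benzyloxy)phenyl]-4-[(2R,3S)-3,5,7-tris(benzyloxy)-2-(3,4-bis(benzyloxy)phenyl)chroman-8-yl]chroman-4-ol, C4 epimers | c1ccccc1COc1ccc2c(c1)O[C@H](c1ccc(OCc3ccccc3)c(OCc3ccccc3)c1)CC2(O)c1c(OCc3ccccc3)cc(OCc3ccccc3)c2c1O[C@H](c1ccc(OCc3ccccc3)c(OCc3ccccc3)c1)[C@@H](OCc1ccccc1)C2
F4 | step 5 | 2-allyloxy-4-benzyloxybenzaldehyde | O=Cc1ccc(OCc2ccccc2)cc1OCC=C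
F5 | step 5 | (2-allyloxy-4-benzyloxyphenyl)[(2R,3S)-3,5,7-tris(benzyloxy)-2-(3,4-bis(benzyloxy)phenyl)chroman-8-yl]methanol, both carbinol epimers | OC(c1ccc(OCc3ccccc3)cc1OCC=C)c1c(OCc3ccccc3)cc(OCc3ccccc3)c2c1O[C@H](c1ccc(OCc3ccccc3)c(OCc3ccccc3)c1)[C@@H](OCc1ccccc1)C2
F0 | step 7 | none | none
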